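## Retrosynthetic overview

1. The route rests on ring C of unit 1 (the flavan-3,4-diol): its oxygen O1 joins C2 of an all-cis C2–C3–C4 triol array to the ring A carbon C8a, so the ring can be closed at O1–C8a from an acyclic triol while C2, C3 and the ionisable benzylic C4–O bond stay untouched.
2. Interflavan bonds: C4(unit 3)–C6(unit 2) by syn arylboration of the unit 3 flav-3-ene with the unit 2 aryl bromide (2,3-trans-3,4-cis); C4(unit 2)–C6(unit 1) by aryl-metal addition to the unit 2 flavanone, dehydration and hydroboration (2,3-trans-3,4-trans).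
3. Unit 1 precursor: an acyclic 1,3-diarylpropane-1,2,3-triol derivative from 2-bromoisovanillin, by an anti-selective glycolate Mukaiyama aldol (C3, C4) and a chelation-controlled aryl Grignard addition (C2).
4. Units 2 and 3: one (2S)-flavanone from gallacetophenone through the chromone and a rhodium-catalysed conjugate arylation.
5. Ring order: ring C of units 2 and 3 at the chromone stage, ring C of unit 1 in the key step; all benzene rings are bought; desilylation and hydrogenolysis end the route.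

Key step: step 9

Assumptions (chemistry): flavan numbering is used for all units and for the acyclic chain (C2 bears ring B, C4 bears ring A); unit 1 is the flavan-3,4-diol, unit 2 the middle unit, unit 3 the terminal flavan-3-ol. The ligand antipodes in steps 5 and 13 are assigned by analogy with the closest precedents of these reactions; both antipodes are available and would be exchanged if the sense proved opposite. Compound 13 is bought as a THF solution. Steps 2 and 11 each consume two equivalents of benzyl bromide 3.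

## Route

Step 1
Reactants: 1 2-bromo-3-hydroxy-4-methoxybenzaldehyde (2-bromoisovanillin)
Product: 2 2-bromo-3,4-dihydroxybenzaldehyde
Conditions: BBr3, CH2Cl2, −78 °C → rt; H2O
Reagents that add atoms: none
Why: Lewis-acid cleavage of the aryl methyl ether (boron coordinates the ether oxygen, bromide removes the methyl group by SN2); aldehyde and aryl bromide are inert.

Step 2
Reactants: 2 2-bromo-3,4-dihydroxybenzaldehyde; 3 benzyl bromide
Product: 4 3,4-bis(benzyloxy)-2-bromobenzaldehyde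
Conditions: BnBr (2.3 equiv), K2CO3, DMF, 60 °C
Reagents that add atoms: benzyl bromide, BrCc1ccccc1 (the second equivalent of 3)
Why: Twofold Williamson etherification of both phenoxides, one equivalent of benzyl bromide per hydroxyl, installs the hydrogenolysable phenol protection used throughout.

Step 3
Reactants: 5 benzyloxyacetyl chloride; 6 ethanethiol
Product: 7 S-ethyl 2-(benzyloxy)ethanethioate
Conditions: pyridine, CH2Cl2, 0 °C → rt
Reagents that add atoms: none
Why: Acyl substitution of the acid chloride by the thiol gives the glycolate thioester needed for the aldol donor.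

Step 4
Reactants: 7 S-ethyl 2-(benzyloxy)ethanethioate
Product: 9 [(E)-2-(benzyloxy)-1-(ethylsulfanyl)ethenyl]oxy(trimethyl)silane (benzyloxy cis to siloxy), via lithium enolate 8 (not isolated)
Conditions: LiN(i-Pr)2, THF, −78 °C; Me3SiCl, −78 °C → rt
Reagents that add atoms: chlorotrimethylsilane, C[Si](C)(C)Cl
Why: Kinetic deprotonation gives the lithium-chelated enolate with the benzyloxy oxygen cis to O–Li, and O-silylation fixes this single enol silane geometry (the "Z" enol silane of glycolate nomenclature).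

Step 5
Reactants: 4 3,4-bis(benzyloxy)-2-bromobenzaldehyde; 9 silyl ketene thioacetal
Product: 10 S-ethyl (2R,3R)-2-(benzyloxy)-3-[3,4-bis(benzyloxy)-2-bromophenyl]-3-hydroxypropanethioate
Conditions: Sn(OTf)2, (S)-1-ethyl-2-(piperidin-1-ylmethyl)pyrrolidine, n-Bu2Sn(OAc)2, CH2Cl2, −78 °C; aq. NaHCO3
Reagents that add atoms: none
Why: Asymmetric Mukaiyama aldol promoted by divalent tin triflate and a chiral diamine; the open transition state of the benzyloxy enol silane is anti-selective and the diamine–tin complex selects the aldehyde face, setting C3 and C4 with the C3–O/C4–O anti relationship (2R,3R), and the aqueous work-up releases the free aldol.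

Step 6
Reactants: 10 aldol adduct
Product: 11 S-ethyl (2R,3R)-2-(benzyloxy)-3-[3,4-bis(benzyloxy)-2-bromophenyl]-3-[(tert-butyldimethylsilyl)oxy]propanethioate
Conditions: t-BuMe2SiOTf, 2,6-lutidine, CH2Cl2, −78 → 0 °C
Reagents that add atoms: tert-butyldimethylsilyl trifluoromethanesulfonate, CC(C)(C)[Si](C)(C)OS(=O)(=O)C(F)(F)F
Why: Silyl triflate with a hindered base silylates the benzylic C4 hydroxyl without retro-aldol cleavage; this is the fluoride-labile, non-chelating group wanted at C4.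

Step 7
Reactants: 11 silylated thioester
Product: 12 (2R,3R)-2-(benzyloxy)-3-[3,4-bis(benzyloxy)-2-bromophenyl]-3-[(tert-butyldimethylsilyl)oxy]propanal
Conditions: i-Bu2AlH, CH2Cl2, −78 °C; aq. potassium sodium tartrate
Reagents that add atoms: none
Why: Partial reduction of the thioester stops at the aluminium hemithioacetal, which releases the aldehyde on work-up; the α-centre is not touched at −78 °C.

Step 8
Reactants: 12 aldehyde; 13 4-(benzyloxy)phenylmagnesium bromide
Product: 14 (1R,2S,3R)-2-(benzyloxy)-1-[4-(benzyloxy)phenyl]-3-[3,4-bis(benzyloxy)-2-bromophenyl]-3-[(tert-butyldimethylsilyl)oxy]propan-1-ol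
Conditions: MgBr2·OEt2, CH2Cl2, −78 °C; then 13 (THF), −78 → −40 °C; aq. NH4Cl
Reagents that add atoms: none
Why: Chelation-controlled (Cram-chelate) Grignard addition: magnesium bridges the aldehyde oxygen and the α-benzyloxy oxygen, the silyl ether does not chelate, and the aryl group enters from the side of the α-hydrogen, setting C2 syn to C3–OBn.

Step 9
Reactants: 14 acyclic triol derivative (free C2–OH, C3–OBn, C4–OSi, ring A bromide)
Product: 15 (2R,3S,4R)-3,7,8-tris(benzyloxy)-2-[4-(benzyloxy)phenyl]-4-[(tert-butyldimethylsilyl)oxy]chromane (all-cis protected unit 1)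
Conditions: CuI (10 mol%), 3,4,7,8-tetramethyl-1,10-phenanthroline (20 mol%), Cs2CO3, toluene, 110 °C, Ar
Reagents that add atoms: none
Why: Cs2CO3 deprotonates the only free hydroxyl (C2–OH), and the phenanthroline-bound monovalent copper alkoxide activates the ring A C8a–Br bond (oxidative addition to a trivalent aryl copper alkoxide or its concerted equivalent); C–O reductive elimination then forms O1–C8a and returns monovalent copper. The closest known reaction type is the copper-catalysed Ullmann-type O-arylation of aliphatic alcohols with aryl halides, used intramolecularly to make chromans. Ring C of unit 1 closes in a six-membered mode, exo with respect to the C8a–Br bond, through a seven-membered aryl–copper–alkoxide chelate; no other ring forms. No stereocentre is created: the bonds at C2, C3 and C4 are not touched, so the C2/C3 syn and C3/C4 anti relationships of 14 become the all-cis chroman with retention. The step needs selectivity for the C2 oxygen and survival of the benzylic C4–O bond; the benzyl ether at C3 and the silyl ether at C4 leave only the six-membered closure open (a silyl shift from O4 to O2 would be reversible and its product cannot cyclise), and the basic, non-ionising medium cannot form the C4 benzylic cation that acid would.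

Step 10
Reactants: 15 protected unit 1
Product: 16 (2R,3S,4R)-3,7,8-tris(benzyloxy)-2-[4-(benzyloxy)phenyl]-6-bromo-4-[(tert-butyldimethylsilyl)oxy]chromane
Conditions: NBS, NaHCO3, MeCN/CH2Cl2, −20 → 0 °C, dark
Reagents that add atoms: N-bromosuccinimide, O=C1CCC(=O)N1Br
Why: Electrophilic aromatic bromination goes to C6, which is para to O1 and ortho to the 7-benzyloxy group, while C5 is shielded by the C4 silyl ether and activated only by the twisted 8-benzyloxy group; buffering keeps the C4–O bond intact.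

Step 11
Reactants: 17 1-(2,3,4-trihydroxyphenyl)ethanone (gallacetophenone); 3 benzyl bromide
Product: 18 1-[3,4-bis(benzyloxy)-2-hydroxyphenyl]ethanone
Conditions: BnBr (2.1 equiv), K2CO3, acetone, reflux
Reagents that add atoms: benzyl bromide, BrCc1ccccc1 (the second equivalent of 3)
Why: Twofold Williamson etherification, one equivalent of benzyl bromide per hydroxyl, is selective for the 3- and 4-hydroxyls because the 2-hydroxyl is hydrogen-bonded to the ketone and the least nucleophilic.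

Step 12
Reactants: 18 dibenzylated acetophenone
Product: 20 7,8-bis(benzyloxy)-4H-chromen-4-one, via enaminone 19 (not isolated)
Conditions: Me2NCH(OMe)2, toluene, 100 °C; then conc. HCl, CH2Cl2, 40 °C
Reagents that add atoms: N,N-dimethylformamide dimethyl acetal, COC(OC)N(C)C
Why: Condensation of the methyl ketone gives the enaminone, and acid-promoted addition–elimination of the phenol with loss of dimethylamine closes ring C of units 2 and 3 as the chromone.

Step 13
Reactants: 20 chromone; 21 4-(benzyloxy)phenylboronic acid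
Product: 22 (2S)-7,8-bis(benzyloxy)-2-[4-(benzyloxy)phenyl]chroman-4-one
Conditions: [Rh(OH)(cod)]2 (1.5 mol%), (S)-MeO-F12-BIPHEP (3.3 mol%), toluene/H2O, 40 °C
Reagents that add atoms: none
Why: Rhodium-catalysed asymmetric 1,4-addition (Hayashi–Miyaura reaction): the aryl rhodium species adds to C2 of the chromone on the face chosen by the biaryl diphosphine, and protonation of the rhodium enolate gives the (2S)-flavanone.

Step 14
Reactants: 22 (2S)-flavanone
Product: 23 (2S)-7,8-bis(benzyloxy)-2-[4-(benzyloxy)phenyl]-6-bromochroman-4-one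
Conditions: NBS, DMF, 0 °C → rt, dark
Reagents that add atoms: N-bromosuccinimide, O=C1CCC(=O)N1Br
Why: Electrophilic aromatic bromination at C6 (para to O1, ortho to 7-OBn, meta to the acyl-bearing carbon) is faster than attack on ring B with its single oxygen donor; neutral conditions avoid α-bromination and ring opening.

Step 15
Reactants: 22 (2S)-flavanone
Product: 24 (2S,4S)-7,8-bis(benzyloxy)-2-[4-(benzyloxy)phenyl]chroman-4-ol (2,4-cis major; the C4 epimer is carried along)
Conditions: NaBH4, THF/MeOH, 0 °C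
Reagents that add atoms: none
Why: Hydride reduction of the ketone; the C4 configuration is irrelevant because C4 becomes sp2 in the next step.

Step 16
Reactants: 24 flavan-4-ol
Product: 25 (2S)-7,8-bis(benzyloxy)-2-[4-(benzyloxy)phenyl]-2H-chromene (unit 3 flav-3-ene)
Conditions: p-TsOH·H2O (2 mol%), 4 Å MS, toluene, 70 °C, dark
Reagents that add atoms: none
Why: Acid-catalysed E1 dehydration through the para-alkoxybenzyl cation at C4 gives the styrene-type C3=C4 bond; C2 is not involved.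

Step 17
Reactants: 16 unit 1 bromide; 23 unit 2 bromoflavanone
Product: 28 dimer carbinol (unit 2 as 6-bromo-4-hydroxyflavan bonded at C4 to C6 of unit 1; both C4 epimers), via aryllithium 26 (not isolated), via aryl cerium dichloride 27 (not isolated)
Conditions: t-BuLi (2.05 equiv), THF, −78 °C; CeCl3 (anhydrous), −78 °C; then 23, −78 → −40 °C; aq. NH4Cl
Reagents that add atoms: none
Why: Bromine–lithium exchange at C6, transmetalation to the weakly basic organocerium reagent and 1,2-addition to the flavanone carbonyl form the C4(unit 2)–C6(unit 1) bond without enolisation or attack on the aryl bromide of 23; the new carbinol centre is removed in step 18.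

Step 18
Reactants: 28 dimer carbinol
Product: 29 dimer flav-3-ene ((2S)-6-bromo-2H-chromene of unit 2 carrying C6 of unit 1 at C4)
Conditions: PPTS (10 mol%), 4 Å MS, toluene, 40 °C, dark
Reagents that add atoms: none
Why: E1 dehydration of the tertiary diaryl carbinol needs only a weak acid, which leaves the secondary benzylic silyl ether of unit 1 alone; only the C3 hydrogens can be lost.

Step 19
Reactants: 29 dimer flav-3-ene
Product: 31 dimer alcohol (unit 2 = (2R,3S)-2,3-trans-3,4-trans-6-bromoflavan-3-ol with C6 of unit 1 at C4), via alkylborane 30 (not isolated)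
Conditions: BH3·THF, THF, 0 °C → rt; then 2 M NaOH, 30% H2O2, 0 °C → rt
Reagents that add atoms: borane, B (boron of 30); hydrogen peroxide, OO
Why: Hydroboration–oxidation: boron adds to C3 (the less substituted carbon, β to both aryl groups) and hydrogen to C4, syn and on the face opposite the C2 aryl group; oxidation with retention gives C3–OH trans to C2-aryl and trans to the C4 aryl group.

Step 20
Reactants: 31 dimer alcohol
Product: 32 dimer triethylsilyl ether (unit 2 C3–OSiEt3)
Conditions: Et3SiOTf, 2,6-lutidine, CH2Cl2, −40 → 0 °C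
Reagents that add atoms: triethylsilyl trifluoromethanesulfonate, CC[Si](CC)(CC)OS(=O)(=O)C(F)(F)F
Why: Silylation masks the secondary hydroxyl so that no alkoxide competes in the base-mediated step 21; the group leaves with the C4 silyl ether in step 22.

Step 21
Reactants: 32 dimer aryl bromide; 25 unit 3 flav-3-ene
Product: 34 trimer alcohol (unit 3 = (2R,3S)-2,3-trans-3,4-cis-flavan-3-ol bonded at C4 to C6 of unit 2), via pinacol boronate 33 (not isolated)
Conditions: 25 (1.5 equiv), B2pin2, (SIMes)CuCl (10 mol%), (RuPhos)Pd(2′-aminobiphenyl-2-yl)(OMs) (third-generation RuPhos palladacycle, 5 mol%), NaOtBu, toluene/THF, rt; then 2 M NaOH, 30% H2O2, THF, 0 °C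
Reagents that add atoms: bis(pinacolato)diboron, CC1(C)OB(OC1(C)C)B1OC(C)(C)C(C)(C)O1 (boron of 33); hydrogen peroxide, OO
Why: Copper/palladium-cocatalysed arylboration of a cyclic alkenyl arene: the copper boryl species adds syn across C3=C4 of 25 on the face opposite the C2 aryl group (boron at C3, copper at benzylic C4); stereoretentive transfer of C4 to the aryl palladium bromide from 32 and reductive elimination form the C4(unit 3)–C6(unit 2) bond cis to boron, and oxidation with retention gives the 2,3-trans-3,4-cis unit 3.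

Step 22
Reactants: 34 trimer alcohol
Product: 35 deca-O-benzyl trimer (free C4–OH in unit 1, free C3–OH in units 2 and 3)
Conditions: n-Bu4NF, THF, 0 °C → rt
Reagents that add atoms: none
Why: Fluoride cleaves both silyl ethers under non-acidic conditions, so the benzylic C4–OH of unit 1 is released without ionisation.

Step 23
Reactants: 35 deca-O-benzyl trimer
Product: 36 target trimer CNP0140823.3
Conditions: H2 (1 atm), Pd(OH)2/C, THF/MeOH, rt
Reagents that add atoms: none
Why: Hydrogenolysis removes the nine aryl benzyl ethers and the C3 benzyl ether of unit 1 in neutral medium; the interflavan C–C bonds and the C2–O1 bonds persist, and the reaction is stopped at full debenzylation to keep the C4 hydroxyl of unit 1.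

## Compound list

1 | 2-bromo-3-hydroxy-4-methoxybenzaldehyde | COc1ccc(C=O)c(Br)c1O | starting material
2 | 2-bromo-3,4-dihydroxybenzaldehyde | Oc1ccc(C=O)c(Br)c1O | intermediate
3 | benzyl bromide | BrCc1ccccc1 | starting material
4 | 3,4-bis(benzyloxy)-2-bromobenzaldehyde | O=Cc1ccc(OCc2ccccc2)c(OCc2ccccc2)c1Br | intermediate
5 | benzyloxyacetyl chloride | O=C(Cl)COCc1ccccc1 | starting material
6 | ethanethiol | CCS | starting material
7 | S-ethyl 2-(benzyloxy)ethanethioate | CCSC(=O)COCc1ccccc1 | intermediate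
8 | lithium enolate of 7 (benzyloxy cis to O–Li; not isolated) | CCS/C(O[Li])=C/OCc1ccccc1 | intermediate
9 | [(E)-2-(benzyloxy)-1-(ethylsulfanyl)ethenyl]oxy(trimethyl)silane (benzyloxy cis to siloxy) | CCS/C(O[Si](C)(C)C)=C/OCc1ccccc1 | intermediate
10 | S-ethyl (2R,3R)-2-(benzyloxy)-3-[3,4-bis(benzyloxy)-2-bromophenyl]-3-hydroxypropanethioate | CCSC(=O)[C@H](OCc1ccccc1)[C@H](O)c1ccc(OCc2ccccc2)c(OCc2ccccc2)c1Br | intermediate
11 | S-ethyl (2R,3R)-2-(benzyloxy)-3-[3,4-bis(benzyloxy)-2-bromophenyl]-3-[(tert-butyldimethylsilyl)oxy]propanethioate | CCSC(=O)[C@H](OCc1ccccc1)[C@H](O[Si](C)(C)C(C)(C)C)c1ccc(OCc2ccccc2)c(OCc2ccccc2)c1Br | intermediate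
12 | (2R,3R)-2-(benzyloxy)-3-[3,4-bis(benzyloxy)-2-bromophenyl]-3-[(tert-butyldimethylsilyl)oxy]propanal | O=C[C@H](OCc1ccccc1)[C@H](O[Si](C)(C)C(C)(C)C)c1ccc(OCc2ccccc2)c(OCc2ccccc2)c1Br | intermediate
13 | 4-(benzyloxy)phenylmagnesium bromide | Br[Mg]c1ccc(OCc2ccccc2)cc1 | starting material
14 | (1R,2S,3R)-2-(benzyloxy)-1-[4-(benzyloxy)phenyl]-3-[3,4-bis(benzyloxy)-2-bromophenyl]-3-[(tert-butyldimethylsilyl)oxy]propan-1-ol (key-step precursor) | O[C@H](c1ccc(OCc2ccccc2)cc1)[C@H](OCc1ccccc1)[C@H](O[Si](C)(C)C(C)(C)C)c1ccc(OCc2ccccc2)c(OCc2ccccc2)c1Br | intermediate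
15 | (2R,3S,4R)-3,7,8-tris(benzyloxy)-2-[4-(benzyloxy)phenyl]-4-[(tert-butyldimethylsilyl)oxy]chromane (all-cis; key-step product) | c9ccccc9COc1ccc([C@H]2Oc3c(ccc(OCc9ccccc9)c3OCc9ccccc9)[C@@H](O[Si](C)(C)C(C)(C)C)[C@H]2OCc9ccccc9)cc1 | intermediate
16 | (2R,3S,4R)-3,7,8-tris(benzyloxy)-2-[4-(benzyloxy)phenyl]-6-bromo-4-[(tert-butyldimethylsilyl)oxy]chromane | c9ccccc9COc1ccc([C@H]2Oc3c(cc(Br)c(OCc9ccccc9)c3OCc9ccccc9)[C@@H](O[Si](C)(C)C(C)(C)C)[C@H]2OCc9ccccc9)cc1 | intermediate
17 | 1-(2,3,4-trihydroxyphenyl)ethanone (gallacetophenone) | CC(=O)c1ccc(O)c(O)c1O | starting material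
18 | 1-[3,4-bis(benzyloxy)-2-hydroxyphenyl]ethanone | CC(=O)c1ccc(OCc2ccccc2)c(OCc2ccccc2)c1O | intermediate
19 | (E)-1-[3,4-bis(benzyloxy)-2-hydroxyphenyl]-3-(dimethylamino)prop-2-en-1-one (not isolated) | CN(C)/C=C/C(=O)c1ccc(OCc2ccccc2)c(OCc2ccccc2)c1O | intermediate
20 | 7,8-bis(benzyloxy)-4H-chromen-4-one | O=c1ccoc2c(OCc3ccccc3)c(OCc3ccccc3)ccc12 | intermediate
21 | 4-(benzyloxy)phenylboronic acid | OB(O)c1ccc(OCc2ccccc2)cc1 | starting material
22 | (2S)-7,8-bis(benzyloxy)-2-[4-(benzyloxy)phenyl]chroman-4-one | O=C1C[C@@H](c2ccc(OCc9ccccc9)cc2)Oc2c(OCc9ccccc9)c(OCc9ccccc9)ccc12 | intermediate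
23 | (2S)-7,8-bis(benzyloxy)-2-[4-(benzyloxy)phenyl]-6-bromochroman-4-one | O=C1C[C@@H](c2ccc(OCc9ccccc9)cc2)Oc2c(OCc9ccccc9)c(OCc9ccccc9)c(Br)cc12 | intermediate
24 | (2S,4S)-7,8-bis(benzyloxy)-2-[4-(benzyloxy)phenyl]chroman-4-ol (2,4-cis, major epimer) | O[C@H]1C[C@@H](c2ccc(OCc9ccccc9)cc2)Oc2c(OCc9ccccc9)c(OCc9ccccc9)ccc12 | intermediate
25 | (2S)-7,8-bis(benzyloxy)-2-[4-(benzyloxy)phenyl]-2H-chromene | C1=C[C@@H](c2ccc(OCc9ccccc9)cc2)Oc2c(OCc9ccccc9)c(OCc9ccccc9)ccc12 | intermediate
26 | 6-lithio derivative of 15 (not isolated) | c9ccccc9COc1ccc([C@H]2Oc3c(cc([Li])c(OCc9ccccc9)c3OCc9ccccc9)[C@@H](O[Si](C)(C)C(C)(C)C)[C@H]2OCc9ccccc9)cc1 | intermediate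
27 | 6-(dichlorocerio) derivative of 15 (not isolated) | c9ccccc9COc1ccc([C@H]2Oc3c(cc([Ce](Cl)Cl)c(OCc9ccccc9)c3OCc9ccccc9)[C@@H](O[Si](C)(C)C(C)(C)C)[C@H]2OCc9ccccc9)cc1 | intermediate
28 | dimer carbinol: (2S)-7,8-bis(benzyloxy)-2-[4-(benzyloxy)phenyl]-6-bromochroman-4-ol bearing at C4 the C6 of protected unit 1 (C4 epimers) | c9ccccc9COc1ccc([C@H]2Oc3c(cc(C4(O)C[C@@H](c5ccc(OCc9ccccc9)cc5)Oc5c(OCc9ccccc9)c(OCc9ccccc9)c(Br)cc45)c(OCc9ccccc9)c3OCc9ccccc9)[C@@H](O[Si](C)(C)C(C)(C)C)[C@H]2OCc9ccccc9)cc1 | intermediate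
29 | dimer flav-3-ene: (2S)-7,8-bis(benzyloxy)-2-[4-(benzyloxy)phenyl]-6-bromo-2H-chromene bearing at C4 the C6 of protected unit 1 | c9ccccc9COc1ccc([C@H]2Oc3c(cc(C4=C[C@@H](c5ccc(OCc9ccccc9)cc5)Oc5c(OCc9ccccc9)c(OCc9ccccc9)c(Br)cc45)c(OCc9ccccc9)c3OCc9ccccc9)[C@@H](O[Si](C)(C)C(C)(C)C)[C@H]2OCc9ccccc9)cc1 | intermediate
30 | dimer C3-borane of unit 2 (boron trans to C2-aryl and trans to C4-aryl; not isolated) | c9ccccc9COc1ccc([C@H]2Oc3c(cc([C@@H]4c5cc(Br)c(OCc9ccccc9)c(OCc9ccccc9)c5O[C@H](c5ccc(OCc9ccccc9)cc5)[C@H]4B)c(OCc9ccccc9)c3OCc9ccccc9)[C@@H](O[Si](C)(C)C(C)(C)C)[C@H]2OCc9ccccc9)cc1 | intermediate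
31 | dimer alcohol: unit 2 = (2R,3S)-2,3-trans-3,4-trans-7,8-bis(benzyloxy)-2-[4-(benzyloxy)phenyl]-6-bromochroman-3-ol with C6 of protected unit 1 at C4 | c9ccccc9COc1ccc([C@H]2Oc3c(cc([C@@H]4c5cc(Br)c(OCc9ccccc9)c(OCc9ccccc9)c5O[C@H](c5ccc(OCc9ccccc9)cc5)[C@H]4O)c(OCc9ccccc9)c3OCc9ccccc9)[C@@H](O[Si](C)(C)C(C)(C)C)[C@H]2OCc9ccccc9)cc1 | intermediate
32 | triethylsilyl ether of 31 (unit 2 C3–OSiEt3) | c9ccccc9COc1ccc([C@H]2Oc3c(cc([C@@H]4c5cc(Br)c(OCc9ccccc9)c(OCc9ccccc9)c5O[C@H](c5ccc(OCc9ccccc9)cc5)[C@H]4O[Si](CC)(CC)CC)c(OCc9ccccc9)c3OCc9ccccc9)[C@@H](O[Si](C)(C)C(C)(C)C)[C@H]2OCc9ccccc9)cc1 | intermediate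
33 | trimer pinacol boronate: unit 3 = 2,3-trans-3,4-cis flavan with Bpin at C3, bonded at C4 to C6 of unit 2 (not isolated) | c9ccccc9COc1ccc([C@H]2Oc3c(cc([C@@H]4c5cc([C@H]6c7ccc(OCc9ccccc9)c(OCc9ccccc9)c7O[C@H](c7ccc(OCc9ccccc9)cc7)[C@H]6B8OC(C)(C)C(C)(C)O8)c(OCc9ccccc9)c(OCc9ccccc9)c5O[C@H](c5ccc(OCc9ccccc9)cc5)[C@H]4O[Si](CC)(CC)CC)c(OCc9ccccc9)c3OCc9ccccc9)[C@@H](O[Si](C)(C)C(C)(C)C)[C@H]2OCc9ccccc9)cc1 | intermediate
34 | trimer alcohol: unit 3 = (2R,3S)-2,3-trans-3,4-cis flavan-3-ol; unit 2 C3–OSiEt3; unit 1 C4–OSi(t-Bu)Me2 | c9ccccc9COc1ccc([C@H]2Oc3c(cc([C@@H]4c5cc([C@H]6c7ccc(OCc9ccccc9)c(OCc9ccccc9)c7O[C@H](c7ccc(OCc9ccccc9)cc7)[C@H]6O)c(OCc9ccccc9)c(OCc9ccccc9)c5O[C@H](c5ccc(OCc9ccccc9)cc5)[C@H]4O[Si](CC)(CC)CC)c(OCc9ccccc9)c3OCc9ccccc9)[C@@H](O[Si](C)(C)C(C)(C)C)[C@H]2OCc9ccccc9)cc1 | intermediate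
35 | deca-O-benzyl trimer (benzyl on all nine phenols and on O3 of unit 1; free C4–OH of unit 1 and C3–OH of units 2 and 3) | c9ccccc9COc1ccc([C@H]2Oc3c(cc([C@@H]4c5cc([C@H]6c7ccc(OCc9ccccc9)c(OCc9ccccc9)c7O[C@H](c7ccc(OCc9ccccc9)cc7)[C@H]6O)c(OCc9ccccc9)c(OCc9ccccc9)c5O[C@H](c5ccc(OCc9ccccc9)cc5)[C@H]4O)c(OCc9ccccc9)c3OCc9ccccc9)[C@@H](O)[C@H]2OCc9ccccc9)cc1 | intermediate
36 | CNP0140823.3 (unit 3 2,3-trans-3,4-cis flavan-3-ol, 4→6 to unit 2 2,3-trans-3,4-trans, 4→6 to unit 1 all-cis (2R,3R,4R)-flavan-3,4-diol) | Oc1ccc([C@H]2Oc3c(cc([C@@H]4c5cc([C@H]6c7ccc(O)c(O)c7O[C@H](c7ccc(O)cc7)[C@H]6O)c(O)c(O)c5O[C@H](c5ccc(O)cc5)[C@H]4O)c(O)c3O)[C@@H](O)[C@H]2O)cc1 | target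

## Step count and risks

Total steps: 23. Longest linear sequence: 15 steps (steps 1, 2, 5–10, 17–23, from 1 to 36).

Steps most likely to fail:

Step 21 (arylboration). Process at risk: transfer of the congested benzylic copper centre at C4 of unit 3 to the aryl palladium complex of 32 may be slower than protonation of the C–Cu bond or direct borylation or reduction of the aryl bromide, so that no C4–C6 bond forms. The fallback sets out from 22 and 32 and returns at 35. Soft enolisation of 22 (t-BuMe2SiOTf, Et3N, CH2Cl2, 0 °C) should give the silyl enol ether (2S)-7,8-bis(benzyloxy)-2-[4-(benzyloxy)phenyl]-4-[(tert-butyldimethylsilyl)oxy]-2H-chromene F1. Rubottom oxidation (dimethyldioxirane, acetone/CH2Cl2, −40 °C), with oxygen delivered to the face opposite the C2 aryl group and silyl transfer to the new oxygen, should give the trans ketone (2R,3R)-7,8-bis(benzyloxy)-2-[4-(benzyloxy)phenyl]-3-[(tert-butyldimethylsilyl)oxy]chroman-4-one F2. Bromide 32 is exchanged (t-BuLi, THF, −78 °C) to the aryllithium of 32 F3, which adds to the ketone of F2 to give the tertiary trimer carbinol F4 (C4 epimers). Ionic hydrogenation (Et3SiH, BF3·OEt2, CH2Cl2, −78 °C) should ionise only the doubly benzylic tertiary hydroxyl; hydride enters trans to the C3 silyloxy group, so the aryl group finishes cis to it, giving the 2,3-trans-3,4-cis trimer tris(silyl ether) F5. n-Bu4NF (THF, rt → 40 °C) then removes the three silyl groups and gives 35.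

Step 9 (key O-arylation). Process at risk: slow activation of the doubly ortho-substituted, electron-rich C8a–Br bond, so that oxidation of the benzylic alkoxide, hydrodebromination or base-induced silyl transfer from O4 to O2 consume 14. The fallback sets out from 14 and returns at 15, keeping the O1–C8a disconnection. Aromatic Finkelstein exchange (CuI, trans-N,N′-dimethylcyclohexane-1,2-diamine, NaI, dioxane, 110 °C; no base, so the alcohol does not couple) should give the aryl iodide (1R,2S,3R)-2-(benzyloxy)-1-[4-(benzyloxy)phenyl]-3-[3,4-bis(benzyloxy)-2-iodophenyl]-3-[(tert-butyldimethylsilyl)oxy]propan-1-ol F6. The ring is then closed by palladium catalysis (Pd(OAc)2, 2-(di-tert-butylphosphino)-1,1′-binaphthyl, Cs2CO3, toluene, 65 °C): oxidative addition of zerovalent palladium to the C–I bond and C–O reductive elimination from the aryl palladium alkoxide form the same six-membered ring at lower temperature and give 15.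

Step 17 (aryl-metal addition to the flavanone). Process at risk: deprotonation of the C3 methylene of 23 by the aryl-metal and opening of ring C to the chalcone phenoxide, which destroys the C2 configuration and returns protonated 15. The fallback sets out from 16 and 23 and returns at 29, reversing the polarity of the coupling. The aryllithium 26 is borylated (2-isopropoxy-4,4,5,5-tetramethyl-1,3,2-dioxaborolane, THF, −78 °C → rt) to the unit 1 C6 pinacol boronate F7. Ketone 23 is converted without a free enolate (Tf2O, 2,6-di-tert-butyl-4-methylpyridine, CH2Cl2, 0 °C) into the enol triflate (2S)-7,8-bis(benzyloxy)-2-[4-(benzyloxy)phenyl]-6-bromo-2H-chromen-4-yl trifluoromethanesulfonate F8. Suzuki–Miyaura coupling (Pd(PPh3)4, K3PO4, THF/H2O, 40 °C), in which the alkenyl triflate should react ahead of the hindered, electron-rich aryl bromide, gives 29 directly.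

## Further compounds

F1 | step 21 | (2S)-7,8-bis(benzyloxy)-2-[4-(benzyloxy)phenyl]-4-[(tert-butyldimethylsilyl)oxy]-2H-chromene | CC(C)(C)[Si](C)(C)OC1=C[C@@H](c2ccc(OCc9ccccc9)cc2)Oc2c(OCc9ccccc9)c(OCc9ccccc9)ccc12
F2 | step 21 | (2R,3R)-7,8-bis(benzyloxy)-2-[4-(benzyloxy)phenyl]-3-[(tert-butyldimethylsilyl)oxy]chroman-4-one | O=C1[C@H](O[Si](C)(C)C(C)(C)C)[C@@H](c2ccc(OCc9ccccc9)cc2)Oc2c(OCc9ccccc9)c(OCc9ccccc9)ccc12
F3 | step 21 | aryllithium of 32 (lithium at C6 of unit 2) | c9ccccc9COc1ccc([C@H]2Oc3c(cc([C@@H]4c5cc([Li])c(OCc9ccccc9)c(OCc9ccccc9)c5O[C@H](c5ccc(OCc9ccccc9)cc5)[C@H]4O[Si](CC)(CC)CC)c(OCc9ccccc9)c3OCc9ccccc9)[C@@H](O[Si](C)(C)C(C)(C)C)[C@H]2OCc9ccccc9)cc1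
F4 | step 21 | tertiary trimer carbinol (unit 3 = 2,3-trans-3-silyloxy-4-hydroxyflavan bonded at C4 to C6 of unit 2; C4 epimers) | c9ccccc9COc1ccc([C@H]2Oc3c(cc([C@@H]4c5cc(C6(O)c7ccc(OCc9ccccc9)c(OCc9ccccc9)c7O[C@H](c7ccc(OCc9ccccc9)cc7)[C@H]6O[Si](C)(C)C(C)(C)C)c(OCc9ccccc9)c(OCc9ccccc9)c5O[C@H](c5ccc(OCc9ccccc9)cc5)[C@H]4O[Si](CC)(CC)CC)c(OCc9ccccc9)c3OCc9ccccc9)[C@@H](O[Si](C)(C)C(C)(C)C)[C@H]2OCc9ccccc9)cc1
F5 | step 21 | trimer tris(silyl ether) (unit 3 2,3-trans-3,4-cis with C3–OSi(t-Bu)Me2; unit 2 C3–OSiEt3; unit 1 C4–OSi(t-Bu)Me2) | c9ccccc9COc1ccc([C@H]2Oc3c(cc([C@@H]4c5cc([C@H]6c7ccc(OCc9ccccc9)c(OCc9ccccc9)c7O[C@H](c7ccc(OCc9ccccc9)cc7)[C@H]6O[Si](C)(C)C(C)(C)C)c(OCc9ccccc9)c(OCc9ccccc9)c5O[C@H](c5ccc(OCc9ccccc9)cc5)[C@H]4O[Si](CC)(CC)CC)c(OCc9ccccc9)c3OCc9ccccc9)[C@@H](O[Si](C)(C)C(C)(C)C)[C@H]2OCc9ccccc9)cc1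
F6 | step 9 | (1R,2S,3R)-2-(benzyloxy)-1-[4-(benzyloxy)phenyl]-3-[3,4-bis(benzyloxy)-2-iodophenyl]-3-[(tert-butyldimethylsilyl)oxy]propan-1-ol | O[C@H](c1ccc(OCc2ccccc2)cc1)[C@H](OCc1ccccc1)[C@H](O[Si](C)(C)C(C)(C)C)c1ccc(OCc2ccccc2)c(OCc2ccccc2)c1I
F7 | step 17 | unit 1 C6 pinacol boronate ((2R,3S,4R)-3,7,8-tris(benzyloxy)-2-[4-(benzyloxy)phenyl]-4-[(tert-butyldimethylsilyl)oxy]-6-(4,4,5,5-tetramethyl-1,3,2-dioxaborolan-2-yl)chromane) | c9ccccc9COc1ccc([C@H]2Oc3c(cc(B4OC(C)(C)C(C)(C)O4)c(OCc9ccccc9)c3OCc9ccccc9)[C@@H](O[Si](C)(C)C(C)(C)C)[C@H]2OCc9ccccc9)cc1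
F8 | step 17 | (2S)-7,8-bis(benzyloxy)-2-[4-(benzyloxy)phenyl]-6-bromo-2H-chromen-4-yl trifluoromethanesulfonate | O=S(=O)(OC1=C[C@@H](c2ccc(OCc9ccccc9)cc2)Oc2c(OCc9ccccc9)c(OCc9ccccc9)c(Br)cc12)C(F)(F)F
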